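**Retrosynthetic overview**
1. Target 21 ⇒ 6β-alcohol 17 + (E)-4-acetoxycinnamic acid 18 (ester C–O bond, made last).
2. 17 ⇒ eudesm-3-en-6-one 14/16: C5–H by kinetic protonation of the 3,5-dien-6-olate, C6–OH by α-face hydride delivery.
3. Ring A (formed last) ⇒ C3=C4 by a reversed-polarity olefination. The enone β-carbon C4 of 12 becomes a nucleophilic phosphonium β-ylide (homoenolate equivalent) and attacks the C3 aldehyde; both carbons are natively electrophilic.
4. 12 ⇒ (S)-piperitone 4 + propanal homoenolate-equivalent Grignard 5 (C1–C10 bond, quaternary carbon) + acetaldehyde 6 (C4 and C15).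
5. Ring B comes intact from (−)-menthone 1, which supplies the C7 isopropyl stereocentre.

Assumption: eudesmane numbering is used for the decalin (C4 bears the vinylic methyl, C5/C10 are the ring-fusion carbons, C6 carries oxygen, C7 the isopropyl group), and the ligand enantiomer in step 2 is taken to be the one that adds the Grignard carbon anti to the isopropyl group (to be confirmed on test scale).

**Step 1**
Reactants: 1 (−)-menthone
Product: 4 (S)-piperitone, via lithium enolate 2 (not isolated), via silyl enol ether 3 (not isolated)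
Conditions: LDA, THF, −78 °C; TMSCl; then Pd(OAc)2 (10 mol%), O2 (1 atm), DMSO, 25 °C
Reagents that add atoms: lithium diisopropylamide CC(C)[N-]C(C)C.[Li+]; chlorotrimethylsilane C[Si](C)(C)Cl
Why: Kinetic deprotonation at the unhindered methylene and silylation give the less substituted silyl enol ether, and Saegusa–Ito oxidation (palladium enolate, β-hydride elimination) installs the enone; the isopropyl-bearing stereocentre is never enolised and stays S.

**Step 2**
Reactants: 4 (S)-piperitone; 5 [2-(1,3-dioxolan-2-yl)ethyl]magnesium bromide; 6 acetaldehyde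
Product: 9 ketol (3S,6S)-3-[2-(1,3-dioxolan-2-yl)ethyl]-2-(1-hydroxyethyl)-6-isopropyl-3-methylcyclohexan-1-one, via magnesium enolate 7 (not isolated), via magnesium aldolate 8 (not isolated)
Conditions: 5 (1.5 equiv), Cu(OTf)2 (3 mol%), chiral imidazolinium chloride (NHC precursor, 4 mol%), Et2O, 0 °C; then 6 (3 equiv), −78 to −40 °C; pH 7 buffer
Reagents that add atoms: none
Why: Copper-catalysed asymmetric conjugate addition of the propanal homoenolate-equivalent Grignard creates the quaternary carbon (future C10) under catalyst control, with the new chain anti to the isopropyl group; the regiodefined magnesium enolate is then trapped by aldol addition to acetaldehyde (the two ketol stereocentres are erased in step 3).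

**Step 3**
Reactants: 9 ketol
Product: 12 (2Z,3S,6S)-2-ethylidene-6-isopropyl-3-methyl-3-(3-oxopropyl)cyclohexan-1-one, via ketol mesylate 10 (not isolated), via enone acetal 11 (not isolated)
Conditions: MsCl, Et3N, CH2Cl2, 0 °C; DBU, 25 °C; then 1 M aq. HCl, THF, 25 °C
Reagents that add atoms: methanesulfonyl chloride CS(=O)(=O)Cl; water O
Why: Mesylation and E1cB elimination give the conjugated ethylidene ketone (methyl expected syn to C=O, away from the quaternary carbon; either geometry serves), and acetal hydrolysis frees the aldehyde; the two stereocentres are untouched.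

**Step 4 (key step)**
Reactants: 12 enone aldehyde
Product: 14 (7S,10R)-eudesm-3-en-6-one as a C5-epimer mixture, via phosphonium ylide 13 (not isolated)
Conditions: PBu3 (1.5 equiv), PhOH (20 mol%), toluene (0.02 M), 80 °C, Ar
Reagents that add atoms: tributylphosphine CCCCP(CCCC)CCCC
Why: Proposed new method: PBu3 adds reversibly to C4 of the s-cis enone (phospha-Michael), Morita–Baylis–Hillman turnover is impossible because the α-carbon C5 would carry no hydrogen after an aldol, so phenol-shuttled proton transfer from C4 to C5 gives the C4 phosphonium ylide 13, a β-carbanion (homoenolate-type) form of the enone, which is trapped irreversibly by intramolecular Wittig olefination of the C3 aldehyde to close ring A with the C3=C4 bond and expel Bu3P=O; the closest known reaction types are phosphine-mediated Michael addition/intramolecular Wittig annulations of enones and the Schweizer annulation of vinylphosphonium salts; C5 forms as an epimer mixture that is corrected in step 5, while C7 and C10 are only carried.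

**Step 5**
Reactants: 14 eudesm-3-en-6-one mixture
Product: 17 (5R,6R,7S,10R)-eudesm-3-en-6-ol (6β-OH), via potassium dienolate 15 (not isolated), via trans-fused ketone 16 (not isolated)
Conditions: KOtBu (3 equiv), t-BuOH/THF, 25 °C, Ar; 10% aq. AcOH, −20 °C; cold extraction, then at once NaBH4, CeCl3·7H2O, MeOH, −40 °C
Reagents that add atoms: potassium tert-butoxide CC(C)(C)[O-].[K+]
Why: Excess tert-butoxide funnels both C5 epimers (and any conjugated isomer) into one 3,5-dien-6-olate, kinetic deconjugative α-protonation occurs at C5 anti to the axial C10 methyl to give the trans ring fusion, and Luche-type borohydride reduction delivers hydride to C6 from the α face (the β face is blocked by the syn-axial C10 methyl, as in 6-oxo steroid reductions) to give the axial 6β-alcohol.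

**Step 6**
Reactants: 17 eudesm-3-en-6β-ol; 18 (E)-4-acetoxycinnamic acid
Product: 21 (5R,6R,7S,10R)-eudesm-3-en-6-yl (E)-3-(4-hydroxyphenyl)prop-2-enoate, via mixed anhydride 19 (not isolated), via O-acetyl ester 20 (not isolated)
Conditions: 18, 2,4,6-Cl3C6H2COCl, Et3N, THF, 25 °C; 17, DMAP, toluene, 60 °C; then pyrrolidine, 0 °C
Reagents that add atoms: 2,4,6-trichlorobenzoyl chloride O=C(Cl)c1c(Cl)cc(Cl)cc1Cl
Why: Yamaguchi esterification acylates the hindered axial alcohol with retention at C6 and keeps the E alkene, and pyrrolidine aminolysis then removes only the aryl acetate, leaving the hindered cinnamate ester intact.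

**Compound list**
1 | (−)-menthone, (2S,5R)-2-isopropyl-5-methylcyclohexan-1-one | C[C@@H]1CC[C@H](C(=O)C1)C(C)C | starting material
2 | lithium (3R,6S)-6-isopropyl-3-methylcyclohex-1-en-1-olate | C[C@@H]1CC[C@H](C(O[Li])=C1)C(C)C | intermediate
3 | trimethyl{[(3R,6S)-6-isopropyl-3-methylcyclohex-1-en-1-yl]oxy}silane | C[C@@H]1CC[C@H](C(O[Si](C)(C)C)=C1)C(C)C | intermediate
4 | (S)-piperitone, (6S)-6-isopropyl-3-methylcyclohex-2-en-1-one | CC1=CC(=O)[C@H](C(C)C)CC1 | intermediate
5 | [2-(1,3-dioxolan-2-yl)ethyl]magnesium bromide | Br[Mg]CCC1OCCO1 | starting material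
6 | acetaldehyde | CC=O | starting material
7 | bromomagnesium enolate of the conjugate adduct (chain anti to isopropyl) | Br[Mg]OC1=C[C@](C)(CCC2OCCO2)CC[C@H]1C(C)C | intermediate
8 | bromomagnesium aldolate of 9 | CC(O[Mg]Br)C1C(=O)[C@H](C(C)C)CC[C@@]1(C)CCC2OCCO2 | intermediate
9 | (3S,6S)-3-[2-(1,3-dioxolan-2-yl)ethyl]-2-(1-hydroxyethyl)-6-isopropyl-3-methylcyclohexan-1-one (mixture at C2 and carbinol carbon) | CC(O)C1C(=O)[C@H](C(C)C)CC[C@@]1(C)CCC2OCCO2 | intermediate
10 | methanesulfonate of ketol 9 | CC(OS(C)(=O)=O)C1C(=O)[C@H](C(C)C)CC[C@@]1(C)CCC2OCCO2 | intermediate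
11 | (2Z,3S,6S)-3-[2-(1,3-dioxolan-2-yl)ethyl]-2-ethylidene-6-isopropyl-3-methylcyclohexan-1-one | O=C1[C@H](C(C)C)CC[C@@](C)(CCC2OCCO2)/C1=C/C | intermediate
12 | (2Z,3S,6S)-2-ethylidene-6-isopropyl-3-methyl-3-(3-oxopropyl)cyclohexan-1-one | O=C1[C@H](C(C)C)CC[C@@](C)(CCC=O)/C1=C/C | intermediate
13 | tributylphosphonium ylide at the former enone β-carbon (C5 unspecified) | CCCC[P+](CCCC)(CCCC)[C-](C)C1C(=O)[C@H](C(C)C)CC[C@@]1(C)CCC=O | intermediate
14 | (7S,10R)-eudesm-3-en-6-one, mixture of C5 epimers | CC1=CCC[C@]2(C)CC[C@@H](C(C)C)C(=O)C12 | intermediate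
15 | potassium (7S,10R)-eudesma-3,5-dien-6-olate | CC1=CCC[C@]2(C)CC[C@@H](C(C)C)C([O-])=C12.[K+] | intermediate
16 | (5R,7S,10R)-eudesm-3-en-6-one (5α-H, trans-fused) | CC1=CCC[C@]2(C)CC[C@@H](C(C)C)C(=O)[C@@H]12 | intermediate
17 | (5R,6R,7S,10R)-eudesm-3-en-6-ol (5α-H, 6β-OH, 7β-isopropyl, 10β-methyl) | CC1=CCC[C@]2(C)CC[C@@H](C(C)C)[C@@H](O)[C@@H]12 | intermediate
18 | (E)-4-acetoxycinnamic acid | CC(=O)Oc1ccc(/C=C/C(=O)O)cc1 | starting material
19 | (E)-4-acetoxycinnamic 2,4,6-trichlorobenzoic anhydride | CC(=O)Oc1ccc(/C=C/C(=O)OC(=O)c2c(Cl)cc(Cl)cc2Cl)cc1 | intermediate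
20 | (5R,6R,7S,10R)-eudesm-3-en-6-yl (E)-3-(4-acetoxyphenyl)prop-2-enoate | CC1=CCC[C@]2(C)CC[C@@H](C(C)C)[C@@H](OC(=O)/C=C/c3ccc(OC(C)=O)cc3)[C@@H]12 | intermediate
21 | CNP0220414.1, (5R,6R,7S,10R)-eudesm-3-en-6-yl (E)-3-(4-hydroxyphenyl)prop-2-enoate | CC1=CCC[C@]2(C)CC[C@@H](C(C)C)[C@@H](OC(=O)/C=C/c3ccc(O)cc3)[C@@H]12 | target

**Step count**
Total steps: 6. Longest linear sequence: 6 steps, from (−)-menthone 1 to 21.

**Three steps most likely to fail, with fallbacks**

Step 4, the key ring closure. The phosphine adduct of a β-substituted enone is only lightly populated and the ylide is not carbonyl-stabilised, so the closure may be slow or lose out to aldehyde self-condensation. The fallback sets out from 12 and returns at 16. An N-heterocyclic-carbene-catalysed intramolecular Stetter reaction (thiazolium salt, Et3N, EtOH, 70 °C) adds the C3 acyl anion to C4 and closes ring A as 4α-methyl-5α-eudesmane-3,6-dione F1, in which all epimerisable centres settle to the all-equatorial trans-decalin. Tf2O with 2,6-di-tert-butyl-4-methylpyridine converts the unhindered C3 ketone into the more substituted enol triflate, 6-oxo-5α-eudesm-3-en-3-yl trifluoromethanesulfonate F2. Reduction with Pd(OAc)2/PPh3, Bu3N and HCO2H in DMF gives 16, which is reduced with NaBH4/CeCl3·7H2O as in the last stage of step 5.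

Step 2, the conjugate addition and aldol. The acetal Grignard may perform poorly in ether, and the intrinsic facial bias of piperitone is weak and may oppose the catalyst. The fallback sets out from 4 and returns at 12. A TiCl4-promoted Hosomi–Sakurai allylation with allyltrimethylsilane (CH2Cl2, −78 °C), with the titanium enolate trapped by acetaldehyde 6, gives (3S,6S)-3-allyl-2-(1-hydroxyethyl)-6-isopropyl-3-methylcyclohexan-1-one F3. TsOH-catalysed dehydration in toluene gives (2Z,3S,6S)-3-allyl-2-ethylidene-6-isopropyl-3-methylcyclohexan-1-one F4, where the epimer at the quaternary carbon can be removed by chromatography. An aldehyde-selective Wacker oxidation (PdCl2(PhCN)2, CuCl2, AgNO2, O2, t-BuOH/MeNO2) then turns the allyl group into the 3-oxopropyl chain of 12.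

Step 5, the protonation and reduction. Protonation at C3 (giving the conjugated enone), the wrong face at C5, or isomerisation of the β,γ-unsaturated ketone before reduction would each cost material. The fallback sets out from 14 and returns at 17. Isopropenyl acetate with catalytic TsOH at reflux converts all isomers of 14 into the isolable dienol acetate 6-acetoxyeudesma-3,5-diene F5. NaBH4 in aqueous ethanol at 0 °C then cleaves the enol ester; the dienol is C-protonated at C5 in the protic medium and the β,γ-unsaturated ketone is reduced as it forms, giving 17.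

**Further compounds**
F1 | step 4 | 4α-methyl-5α-eudesmane-3,6-dione (7β-isopropyl, 10β-methyl) | C[C@@H]1C(=O)CC[C@]2(C)CC[C@@H](C(C)C)C(=O)[C@@H]12
F2 | step 4 | 6-oxo-5α-eudesm-3-en-3-yl trifluoromethanesulfonate | CC1=C(OS(=O)(=O)C(F)(F)F)CC[C@]2(C)CC[C@@H](C(C)C)C(=O)[C@@H]12
F3 | step 2 | (3S,6S)-3-allyl-2-(1-hydroxyethyl)-6-isopropyl-3-methylcyclohexan-1-one | CC(O)C1C(=O)[C@H](C(C)C)CC[C@@]1(C)CC=C
F4 | step 2 | (2Z,3S,6S)-3-allyl-2-ethylidene-6-isopropyl-3-methylcyclohexan-1-one | O=C1[C@H](C(C)C)CC[C@@](C)(CC=C)/C1=C/C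
F5 | step 5 | (7S,10R)-6-acetoxyeudesma-3,5-diene | CC1=CCC[C@]2(C)CC[C@@H](C(C)C)C(OC(C)=O)=C12
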